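**Plan**

- Retrosynthesis: the quinone is traced back to a p-methoxyphenol on ring B, the pyran ether bond O1–C2 is cut, C2 is removed from C3 (leaving boron there), and C3–C1' and C4–C4a are cut together.
- Enabling feature: C3–C4 is a two-carbon unit with ring B on C3 and ring A on C4, i.e. a vinyl group arylated at both carbons. A vinylboron, a ring B aryllithium and a ring A aryl bromide can therefore be merged in one conjunctive coupling, and the boron left on C3 is the handle for C2.
- Forward: the ring B arene (hydroxylation, MOM ether) and the ring A bromide (bromination, benzyl ether) are made separately and joined on vinylboronic pinacol ester. C2 is then added as CH2OH, the pyran ring (ring C) closes by O1–C2 etherification, and ring B is oxidised to the quinone last.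
- Stereochemistry: C3 is the only stereocentre. It is set in the coupling by the chiral ferrocenyl bisphosphine on palladium, kept by the stereoretentive boron-to-carbon shift, and is never a reacting centre afterwards.

Key step: step 5

Assumption: which antipode of the ferrocenyl bisphosphine (MandyPhos type) delivers the S boronate is taken to be settled by a model coupling; the route is written for that antipode.

**Route**

Step 1
Reactants: 1 1,2,3,4-tetramethoxybenzene
Product: 4 2,3,4,5-tetramethoxyphenol, via aryllithium 2 (not isolated), via lithium aryltrimethoxyborate 3 (not isolated)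
Conditions: n-BuLi, TMEDA, THF, 0 °C; B(OMe)3, −78 °C → rt; AcOH, 30% aq. H2O2, 0 °C → rt
Reagents that add atoms: hydrogen peroxide (OO)
Why: Directed ortho-lithiation at one of the two equivalent ring C–H positions beside an OMe, borylation and peroxide oxidation of the aryl–boron bond (hydroxylation via an arylborate) should place the fifth oxygen exactly where the ring B phenol is needed.

Step 2
Reactants: 4 2,3,4,5-tetramethoxyphenol
Product: 5 1,2,3,4-tetramethoxy-5-(methoxymethoxy)benzene
Conditions: NaH, THF, 0 °C; MOMCl, 0 °C → rt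
Reagents that add atoms: chloromethyl methyl ether (COCCl)
Why: Williamson-type O-alkylation of the sodium phenoxide should give the MOM ether, which withstands organolithiums, directs the later lithiation to the one remaining ring C–H and is removable with mild acid.

Step 3
Reactants: 6 2,3,4-trimethoxyphenol
Product: 7 6-bromo-2,3,4-trimethoxyphenol
Conditions: NBS, i-Pr2NH (10 mol%), CH2Cl2, 0 °C → rt
Reagents that add atoms: N-bromosuccinimide (O=C1CCC(=O)N1Br)
Why: Electrophilic aromatic bromination in its amine-mediated ortho-selective form: the free hydroxyl is the strongest donor, its para position is blocked by OMe, and delivery of bromine through the hydrogen-bonded N-bromoamine should place it at C6 next to the hydroxyl rather than at C5.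

Step 4
Reactants: 7 6-bromo-2,3,4-trimethoxyphenol
Product: 8 2-(benzyloxy)-1-bromo-3,4,5-trimethoxybenzene
Conditions: BnBr, K2CO3, DMF, rt
Reagents that add atoms: benzyl bromide (BrCc1ccccc1)
Why: Williamson ether synthesis masks the ring A phenol as a benzyl ether that tolerates the organometallic steps and is orthogonal to the MOM ether on ring B.

Step 5
Reactants: 5 1,2,3,4-tetramethoxy-5-(methoxymethoxy)benzene, 9 vinylboronic acid pinacol ester, 8 2-(benzyloxy)-1-bromo-3,4,5-trimethoxybenzene
Product: 12 pinacol (S)-{2-[2-(benzyloxy)-3,4,5-trimethoxyphenyl]-1-[2-(methoxymethoxy)-3,4,5,6-tetramethoxyphenyl]ethyl}boronate, via aryllithium 10 (not isolated), via vinyl boronate complex 11 (not isolated)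
Conditions: n-BuLi (0.95 equiv to 5), THF, 0 °C; 9, −78 °C → rt; 8, Pd(OAc)2 (2 mol%), 2,2'-bis[(dimethylamino)(phenyl)methyl]-1,1'-bis(diphenylphosphino)ferrocene (one antipode, 2.4 mol%), CF3SO3K, THF, 60 °C
Reagents that add atoms: none
Why: Deprotonation of 5 at its only ring C–H, flanked by the OMOM and OMe oxygens, gives halide-free aryllithium 10, which adds to the boron of 9 to form the tetracoordinate boronate complex 11; zerovalent palladium formed from Pd(OAc)2 and the bisphosphine inserts into the C–Br bond of 8, bromide is exchanged for triflate as KBr separates, and the resulting cationic aryl complex of divalent palladium binds the vinyl group of 11. This π-activation triggers 1,2-migration of ring B from boron to C3 anti to palladium (C3–C1'), and the C4–Pd bond so formed reductively eliminates to make C4–C4a; the closest known reaction is the palladium-catalysed enantioselective conjunctive cross-coupling of vinylboron ate complexes with aryl triflates or halides, here with a migrating aryl group carrying two ortho alkoxy substituents as the demanding feature. No ring closes in this step. C3 is the only new stereocentre: the chiral bisphosphine decides which face of the vinyl group palladium binds, and the anti metallate shift translates this into the S configuration. The step needs the conjunctive pathway to win over direct transfer of vinyl or ring B from boron to palladium and over β-hydride loss; the wide-bite-angle ferrocenyl ligand, the halide-free ate complex and the electron-rich, strongly migrating ring B favour it, and the two ortho alkoxy groups also shield the B–aryl bond from direct transmetallation. Keeping n-BuLi slightly below the amount of 5 prevents butyl from competing as the migrating group.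

Step 6
Reactants: 12 pinacol (S)-{2-[2-(benzyloxy)-3,4,5-trimethoxyphenyl]-1-[2-(methoxymethoxy)-3,4,5,6-tetramethoxyphenyl]ethyl}boronate
Product: 15 (S)-3-[2-(benzyloxy)-3,4,5-trimethoxyphenyl]-2-[2-(methoxymethoxy)-3,4,5,6-tetramethoxyphenyl]propan-1-ol, via chloromethyl boronate complex 13 (not isolated), via homologated pinacol boronate 14 (not isolated)
Conditions: BrCH2Cl, n-BuLi, THF, −78 °C → rt; NaOH, 30% aq. H2O2, 0 °C → rt
Reagents that add atoms: bromochloromethane (ClCBr); hydrogen peroxide (OO)
Why: Matteson homologation followed by boron oxidation: chloromethyllithium made in the flask adds to boron, the secondary benzylic carbon C3 shifts from boron to the CH2 carbon with retention as chloride leaves, and the new primary C–B bond is oxidised to C–O, so C2 should arrive as CH2OH without change at C3.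

Step 7
Reactants: 15 (S)-3-[2-(benzyloxy)-3,4,5-trimethoxyphenyl]-2-[2-(methoxymethoxy)-3,4,5,6-tetramethoxyphenyl]propan-1-ol
Product: 16 6-{(S)-3-hydroxy-2-[2-(methoxymethoxy)-3,4,5,6-tetramethoxyphenyl]propyl}-2,3,4-trimethoxyphenol
Conditions: H2 (1 atm), 10% Pd/C, EtOAc–MeOH, rt
Reagents that add atoms: none
Why: Catalytic hydrogenolysis cleaves only the benzyl aryl ether, leaving the MOM acetal, the methyl ethers and the C3 stereocentre untouched and freeing the ring A phenol alone.

Step 8
Reactants: 16 6-{(S)-3-hydroxy-2-[2-(methoxymethoxy)-3,4,5,6-tetramethoxyphenyl]propyl}-2,3,4-trimethoxyphenol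
Product: 17 (S)-6,7,8-trimethoxy-3-[2-(methoxymethoxy)-3,4,5,6-tetramethoxyphenyl]chromane
Conditions: PPh3, DIAD, THF, 0 °C → rt
Reagents that add atoms: none
Why: Intramolecular Mitsunobu etherification: the only free phenol attacks the phosphonium-activated primary carbon C2 in a 6-exo-tet closure of the pyran ring, C3 is not a reacting centre, and the MOM group on the ring B oxygen prevents the competing five-membered closure.

Step 9
Reactants: 17 (S)-6,7,8-trimethoxy-3-[2-(methoxymethoxy)-3,4,5,6-tetramethoxyphenyl]chromane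
Product: 18 2,3,4,5-tetramethoxy-6-[(S)-6,7,8-trimethoxychroman-3-yl]phenol
Conditions: HCl (cat.), MeOH, 50 °C
Reagents that add atoms: none
Why: Acid-catalysed acetal exchange with methanol removes the MOM group as dimethoxymethane under conditions that leave the aryl methyl ethers, the chroman and the benzylic C3–H alone.

Step 10
Reactants: 18 2,3,4,5-tetramethoxy-6-[(S)-6,7,8-trimethoxychroman-3-yl]phenol
Product: 19 2,3,5-trimethoxy-6-[(S)-6,7,8-trimethoxychroman-3-yl]cyclohexa-2,5-diene-1,4-dione
Conditions: PhI(OAc)2, MeCN–H2O, 0 °C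
Reagents that add atoms: water (O)
Why: Oxidative demethylation of a p-methoxyphenol with a hypervalent iodine reagent: the phenol binds iodine, water adds at the OMe-bearing carbon para to the phenol oxygen and methanol is lost to give the 1,4-quinone, while ring A, which has no free hydroxyl, should be oxidised far more slowly.

**Compound list**

1 | 1,2,3,4-tetramethoxybenzene | COc1ccc(OC)c(OC)c1OC | starting material
2 | (2,3,4,5-tetramethoxyphenyl)lithium | [Li]c1cc(OC)c(OC)c(OC)c1OC | intermediate
3 | lithium trimethoxy(2,3,4,5-tetramethoxyphenyl)borate | [Li+].CO[B-](OC)(OC)c1cc(OC)c(OC)c(OC)c1OC | intermediate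
4 | 2,3,4,5-tetramethoxyphenol | COc1cc(O)c(OC)c(OC)c1OC | intermediate
5 | 1,2,3,4-tetramethoxy-5-(methoxymethoxy)benzene | COCOc1cc(OC)c(OC)c(OC)c1OC | intermediate
6 | 2,3,4-trimethoxyphenol | COc1ccc(O)c(OC)c1OC | starting material
7 | 6-bromo-2,3,4-trimethoxyphenol | COc1cc(Br)c(O)c(OC)c1OC | intermediate
8 | 2-(benzyloxy)-1-bromo-3,4,5-trimethoxybenzene | COc1cc(Br)c(OCc2ccccc2)c(OC)c1OC | intermediate
9 | vinylboronic acid pinacol ester | C=CB1OC(C)(C)C(C)(C)O1 | starting material
10 | [2-(methoxymethoxy)-3,4,5,6-tetramethoxyphenyl]lithium | COCOc1c([Li])c(OC)c(OC)c(OC)c1OC | intermediate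
11 | lithium [2-(methoxymethoxy)-3,4,5,6-tetramethoxyphenyl](pinacolato)(vinyl)borate | [Li+].C=C[B-]1(OC(C)(C)C(C)(C)O1)c2c(OCOC)c(OC)c(OC)c(OC)c2OC | intermediate
12 | pinacol (S)-{2-[2-(benzyloxy)-3,4,5-trimethoxyphenyl]-1-[2-(methoxymethoxy)-3,4,5,6-tetramethoxyphenyl]ethyl}boronate | COCOc1c([C@H](Cc2cc(OC)c(OC)c(OC)c2OCc3ccccc3)B4OC(C)(C)C(C)(C)O4)c(OC)c(OC)c(OC)c1OC | intermediate
13 | lithium (chloromethyl)(pinacolato){(S)-2-[2-(benzyloxy)-3,4,5-trimethoxyphenyl]-1-[2-(methoxymethoxy)-3,4,5,6-tetramethoxyphenyl]ethyl}borate | [Li+].COCOc1c([C@H](Cc2cc(OC)c(OC)c(OC)c2OCc3ccccc3)[B-]4(CCl)OC(C)(C)C(C)(C)O4)c(OC)c(OC)c(OC)c1OC | intermediate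
14 | pinacol (S)-{3-[2-(benzyloxy)-3,4,5-trimethoxyphenyl]-2-[2-(methoxymethoxy)-3,4,5,6-tetramethoxyphenyl]propyl}boronate | COCOc1c([C@H](Cc2cc(OC)c(OC)c(OC)c2OCc3ccccc3)CB4OC(C)(C)C(C)(C)O4)c(OC)c(OC)c(OC)c1OC | intermediate
15 | (S)-3-[2-(benzyloxy)-3,4,5-trimethoxyphenyl]-2-[2-(methoxymethoxy)-3,4,5,6-tetramethoxyphenyl]propan-1-ol | COCOc1c([C@H](Cc2cc(OC)c(OC)c(OC)c2OCc3ccccc3)CO)c(OC)c(OC)c(OC)c1OC | intermediate
16 | 6-{(S)-3-hydroxy-2-[2-(methoxymethoxy)-3,4,5,6-tetramethoxyphenyl]propyl}-2,3,4-trimethoxyphenol | COCOc1c([C@H](Cc2cc(OC)c(OC)c(OC)c2O)CO)c(OC)c(OC)c(OC)c1OC | intermediate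
17 | (S)-6,7,8-trimethoxy-3-[2-(methoxymethoxy)-3,4,5,6-tetramethoxyphenyl]chromane | COCOc1c([C@H]2COc3c(cc(OC)c(OC)c3OC)C2)c(OC)c(OC)c(OC)c1OC | intermediate
18 | 2,3,4,5-tetramethoxy-6-[(S)-6,7,8-trimethoxychroman-3-yl]phenol | Oc1c([C@H]2COc3c(cc(OC)c(OC)c3OC)C2)c(OC)c(OC)c(OC)c1OC | intermediate
19 | 2,3,5-trimethoxy-6-[(S)-6,7,8-trimethoxychroman-3-yl]cyclohexa-2,5-diene-1,4-dione | COC1=C(OC)C(=O)C([C@H]2COc3c(cc(OC)c(OC)c3OC)C2)=C(OC)C1=O | target

**Count**

Total steps: 10. Longest linear sequence: 8 steps (1, 2, 5, 6, 7, 8, 9, 10); steps 3 and 4 form the short ring A branch.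

**Steps most likely to fail**

1. Step 5. The boron-to-carbon shift of the doubly ortho-substituted ring B may be slow, so that direct transfer of vinyl or aryl from boron to palladium, β-hydride loss or poor enantiofacial control take over. The fallback sets out from 8 and from 10 and comes back at 12; it replaces the catalytic coupling by sparteine-mediated lithiation–borylation. Bromine–lithium exchange on 8 (n-BuLi, THF, −78 °C) gives [2-(benzyloxy)-3,4,5-trimethoxyphenyl]lithium F1, which opens ethylene oxide (BF3·OEt2) to 2-[2-(benzyloxy)-3,4,5-trimethoxyphenyl]ethan-1-ol F2. N,N-Diisopropylcarbamoyl chloride and NaH convert this into 2-[2-(benzyloxy)-3,4,5-trimethoxyphenyl]ethyl N,N-diisopropylcarbamate F3. Aryllithium 10, made from 5 as in step 5, is quenched with 2-isopropoxy-4,4,5,5-tetramethyl-1,3,2-dioxaborolane to give 2-[2-(methoxymethoxy)-3,4,5,6-tetramethoxyphenyl]-4,4,5,5-tetramethyl-1,3,2-dioxaborolane F4. Deprotonation of F3 with s-BuLi and (+)-sparteine (Et2O, −78 °C; the antipode expected to lead to the S boronate) should give the configurationally stable (R)-2-[2-(benzyloxy)-3,4,5-trimethoxyphenyl]-1-lithioethyl N,N-diisopropylcarbamate F5. This adds to the boron of F4 with retention to form lithium {(R)-2-[2-(benzyloxy)-3,4,5-trimethoxyphenyl]-1-[(diisopropylcarbamoyl)oxy]ethyl}[2-(methoxymethoxy)-3,4,5,6-tetramethoxyphenyl](pinacolato)borate F6. On warming with MgBr2·OEt2, ring B shifts from boron to carbon with inversion as the carbamate leaves, which should give 12.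

2. Step 6. The short-lived carbenoid may decompose before the hindered secondary boronate captures it, and the electron-rich benzylic C–B bond may be lost by protodeboronation. The fallback sets out from 12 and comes back at 15; it uses a persistent sp2 nucleophile in a Zweifel olefination and then cuts the alkene back to one carbon. Vinyllithium (THF, −78 °C) adds to the boron of 12 to give lithium {(S)-2-[2-(benzyloxy)-3,4,5-trimethoxyphenyl]-1-[2-(methoxymethoxy)-3,4,5,6-tetramethoxyphenyl]ethyl}(pinacolato)(vinyl)borate F7. Iodine induces the shift of C3 from boron to the vinyl carbon with retention, giving pinacol {(3R)-4-[2-(benzyloxy)-3,4,5-trimethoxyphenyl]-1-iodo-3-[2-(methoxymethoxy)-3,4,5,6-tetramethoxyphenyl]butan-2-yl}boronate F8 as a mixture of epimers at the boron-bearing carbon. NaOMe then causes anti elimination to 2-(benzyloxy)-3,4,5-trimethoxy-1-{(R)-2-[2-(methoxymethoxy)-3,4,5,6-tetramethoxyphenyl]but-3-en-1-yl}benzene F9; C3 keeps its spatial arrangement and the descriptor changes by priority only. Cleavage with OsO4 (cat.) and NaIO4 (2,6-lutidine, dioxane–water) gives (S)-3-[2-(benzyloxy)-3,4,5-trimethoxyphenyl]-2-[2-(methoxymethoxy)-3,4,5,6-tetramethoxyphenyl]propanal F10, which is reduced at once with NaBH4 (MeOH, 0 °C) to 15 so that the α-aryl aldehyde has little time to epimerise.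

3. Step 10. Water may attack the ortho OMe-bearing carbon instead of the para one, leading to an ortho-quinone, or the oxidant may go on to attack ring A or the product. The fallback sets out from 18 and comes back at 19; it separates oxidation from unveiling of the quinone. PhI(OAc)2 in dry methanol at 0 °C should trap the para position with methanol and give the quinone monoketal 2,3,4,4,5-pentamethoxy-6-[(S)-6,7,8-trimethoxychroman-3-yl]cyclohexa-2,5-dien-1-one F11. This is isolated free of oxidant and hydrolysed with dilute aqueous acid (THF–water, rt) to 19.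

**Further compounds**

F1 | step 5 | [2-(benzyloxy)-3,4,5-trimethoxyphenyl]lithium | [Li]c1cc(OC)c(OC)c(OC)c1OCc1ccccc1
F2 | step 5 | 2-[2-(benzyloxy)-3,4,5-trimethoxyphenyl]ethan-1-ol | OCCc1cc(OC)c(OC)c(OC)c1OCc1ccccc1
F3 | step 5 | 2-[2-(benzyloxy)-3,4,5-trimethoxyphenyl]ethyl N,N-diisopropylcarbamate | CC(C)N(C(C)C)C(=O)OCCc1cc(OC)c(OC)c(OC)c1OCc1ccccc1
F4 | step 5 | 2-[2-(methoxymethoxy)-3,4,5,6-tetramethoxyphenyl]-4,4,5,5-tetramethyl-1,3,2-dioxaborolane | COCOc1c(B2OC(C)(C)C(C)(C)O2)c(OC)c(OC)c(OC)c1OC
F5 | step 5 | (R)-2-[2-(benzyloxy)-3,4,5-trimethoxyphenyl]-1-lithioethyl N,N-diisopropylcarbamate | [Li][C@H](Cc1cc(OC)c(OC)c(OC)c1OCc1ccccc1)OC(=O)N(C(C)C)C(C)C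
F6 | step 5 | lithium {(R)-2-[2-(benzyloxy)-3,4,5-trimethoxyphenyl]-1-[(diisopropylcarbamoyl)oxy]ethyl}[2-(methoxymethoxy)-3,4,5,6-tetramethoxyphenyl](pinacolato)borate | [Li+].COCOc1c([B-]2(OC(C)(C)C(C)(C)O2)[C@H](Cc3cc(OC)c(OC)c(OC)c3OCc4ccccc4)OC(=O)N(C(C)C)C(C)C)c(OC)c(OC)c(OC)c1OC
F7 | step 6 | lithium {(S)-2-[2-(benzyloxy)-3,4,5-trimethoxyphenyl]-1-[2-(methoxymethoxy)-3,4,5,6-tetramethoxyphenyl]ethyl}(pinacolato)(vinyl)borate | [Li+].COCOc1c([C@H](Cc2cc(OC)c(OC)c(OC)c2OCc3ccccc3)[B-]4(C=C)OC(C)(C)C(C)(C)O4)c(OC)c(OC)c(OC)c1OC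
F8 | step 6 | pinacol {(3R)-4-[2-(benzyloxy)-3,4,5-trimethoxyphenyl]-1-iodo-3-[2-(methoxymethoxy)-3,4,5,6-tetramethoxyphenyl]butan-2-yl}boronate (epimers at C2) | COCOc1c([C@H](Cc2cc(OC)c(OC)c(OC)c2OCc3ccccc3)C(CI)B4OC(C)(C)C(C)(C)O4)c(OC)c(OC)c(OC)c1OC
F9 | step 6 | 2-(benzyloxy)-3,4,5-trimethoxy-1-{(R)-2-[2-(methoxymethoxy)-3,4,5,6-tetramethoxyphenyl]but-3-en-1-yl}benzene | COCOc1c([C@H](Cc2cc(OC)c(OC)c(OC)c2OCc3ccccc3)C=C)c(OC)c(OC)c(OC)c1OC
F10 | step 6 | (S)-3-[2-(benzyloxy)-3,4,5-trimethoxyphenyl]-2-[2-(methoxymethoxy)-3,4,5,6-tetramethoxyphenyl]propanal | COCOc1c([C@H](Cc2cc(OC)c(OC)c(OC)c2OCc3ccccc3)C=O)c(OC)c(OC)c(OC)c1OC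
F11 | step 10 | 2,3,4,4,5-pentamethoxy-6-[(S)-6,7,8-trimethoxychroman-3-yl]cyclohexa-2,5-dien-1-one | O=C1C([C@H]2COc3c(cc(OC)c(OC)c3OC)C2)=C(OC)C(OC)(OC)C(OC)=C1OC
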